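The benzotropolone is cut across its seven-membered ring (C4a, C5, C6, C7, C8, C9, C9a). Because the C6 hydroxyl lies beside C7, the carbon bearing flavan B, C7–C8 is taken from an alkyne and C5, C6, the bridging oxygen and C9 from a 2-benzopyrylium-4-olate fused to the benzenoid ring that holds the gallated flavan A at C1. One [5+2] cycloaddition forms C6–C7 and C8–C9 and delivers the ring at tropolone oxidation level as an oxygen-bridged adduct; a formyl group on the alkyne steers the regiochemistry and is removed afterwards. The precursors are a 1-acetoxyisochroman-4-one (28) and a chromanyl propynal (35), both made from one glycidate-derived hydroxy lactone (8).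

Key step: step 25

Assumption: 1, 3, 10 and 21 are purchased; 27 and 28 are used as mixtures of C1 epimers and the bridgeheads of 37 and 38 are left unassigned, since these centres vanish when the tropolone forms.

Step 1
Reactants: 1 3,5-bis(benzyloxy)phenol
Product: 2 1,3-bis(benzyloxy)-5-(methoxymethoxy)benzene
Conditions: MOMCl, iPr2NEt, CH2Cl2, 0 °C to rt
Reagents that add atoms: chloromethyl methyl ether, COCCl
Why: O-alkylation of the phenol (Williamson type) installs the methoxymethyl ether that directs the next lithiation and is later removed under the lactonisation conditions.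

Step 2
Reactants: 2 1,3-bis(benzyloxy)-5-(methoxymethoxy)benzene; 3 methyl (R)-glycidate
Product: 6 methyl (2R)-3-[2,4-bis(benzyloxy)-6-(methoxymethoxy)phenyl]-2-hydroxypropanoate, via aryllithium 4 (not isolated), via arylmagnesium bromide 5 (not isolated)
Conditions: n-BuLi, THF, 0 °C; MgBr2·OEt2, −78 to 0 °C; CuBr·SMe2 (10 mol%), then 3, −40 to −20 °C; H2O quench
Reagents that add atoms: none
Why: Directed ortho-metalation occurs between the methoxymethoxy and benzyloxy groups, and the copper-catalysed Grignard opening of the glycidate at its CH2 carbon (SN2) leaves the (R)-carbinol, the future C3 of both flavans, untouched.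

Step 3
Reactants: 6 methyl (2R)-3-[2,4-bis(benzyloxy)-6-(methoxymethoxy)phenyl]-2-hydroxypropanoate
Product: 8 (3R)-5,7-bis(benzyloxy)-3-hydroxychroman-2-one, via phenol ester 7 (not isolated)
Conditions: HCl (from AcCl), MeOH, 40 °C; evaporate; TsOH·H2O (cat.), toluene, 80 °C
Reagents that add atoms: none
Why: Acid methanolysis removes the phenolic methoxymethyl group as dimethoxymethane, and the freed ortho-phenol then lactonises onto the methyl ester under acid catalysis without touching the carbinol centre.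

Step 4
Reactants: 8 (3R)-5,7-bis(benzyloxy)-3-hydroxychroman-2-one
Product: 9 (3R)-5,7-bis(benzyloxy)-3-(tert-butyldimethylsilyloxy)chroman-2-one
Conditions: TBSOTf, 2,6-lutidine, CH2Cl2, −78 to 0 °C
Reagents that add atoms: tert-butyldimethylsilyl triflate, CC(C)(C)[Si](C)(C)OS(=O)(=O)C(F)(F)F
Why: Silylation under non-nucleophilic conditions protects the alcohol against the aryllithium without opening the aryl lactone and provides the bulky group that later controls the reduction at C2.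

Step 5
Reactants: 10 2-bromoisovanillin (2-bromo-3-hydroxy-4-methoxybenzaldehyde)
Product: 11 2-bromo-3-hydroxy-6-iodo-4-methoxybenzaldehyde
Conditions: NIS, CF3CO2H (cat.), MeCN, rt
Reagents that add atoms: N-iodosuccinimide, O=C1CCC(=O)N1I
Why: Electrophilic aromatic iodination is directed by the free phenol to its only open para position, which places beside the bromide a second halogen that can be exchanged selectively.

Step 6
Reactants: 11 2-bromo-3-hydroxy-6-iodo-4-methoxybenzaldehyde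
Product: 12 2-bromo-3,4-dihydroxy-6-iodobenzaldehyde
Conditions: BBr3, CH2Cl2, −78 °C to rt; H2O
Reagents that add atoms: none
Why: Lewis acid demethylation of the aryl methyl ether, which could not be removed by the final hydrogenolysis, gives the catechol and leaves the aldehyde and both halogens in place.

Step 7
Reactants: 12 2-bromo-3,4-dihydroxy-6-iodobenzaldehyde
Product: 13 3,4-bis(benzyloxy)-2-bromo-6-iodobenzaldehyde
Conditions: BnBr, K2CO3, DMF, 60 °C
Reagents that add atoms: benzyl bromide, BrCc1ccccc1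
Why: Double Williamson etherification gives both phenols the same hydrogenolysable benzyl group that all other phenols of the route carry.

Step 8
Reactants: 13 3,4-bis(benzyloxy)-2-bromo-6-iodobenzaldehyde
Product: 14 [3,4-bis(benzyloxy)-2-bromo-6-iodophenyl]methanol
Conditions: NaBH4, THF/MeOH, 0 °C
Reagents that add atoms: none
Why: Hydride reduction takes the aldehyde to the benzylic alcohol, because neither a free aldehyde nor an acetal would survive the later silane reduction.

Step 9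
Reactants: 14 [3,4-bis(benzyloxy)-2-bromo-6-iodophenyl]methanol
Product: 15 tert-butyl{[3,4-bis(benzyloxy)-2-bromo-6-iodophenyl]methoxy}diphenylsilane
Conditions: TBDPSCl, imidazole, DMF, rt
Reagents that add atoms: tert-butyl(chloro)diphenylsilane, CC(C)(C)[Si](Cl)(c1ccccc1)c1ccccc1
Why: Silylation gives a bulky ether that resists retro-Brook migration in the ortho-lithiated arene and outlasts the later removal of the secondary silyl ether.

Step 10
Reactants: 15 tert-butyl{[3,4-bis(benzyloxy)-2-bromo-6-iodophenyl]methoxy}diphenylsilane; 9 (3R)-5,7-bis(benzyloxy)-3-(tert-butyldimethylsilyloxy)chroman-2-one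
Product: 17 (2R)-1-[4,5-bis(benzyloxy)-3-bromo-2-(tert-butyldiphenylsilyloxymethyl)phenyl]-3-[2,4-bis(benzyloxy)-6-hydroxyphenyl]-2-(tert-butyldimethylsilyloxy)propan-1-one, via aryllithium 16 (not isolated)
Conditions: n-BuLi (1.0 equiv), THF, −78 °C; then 9, −78 °C; AcOH quench at −78 °C
Reagents that add atoms: none
Why: Iodine–lithium exchange is much faster than bromine–lithium exchange, and 1,2-addition of the aryllithium to the lactone at low temperature should stop after one addition to give the hydroxy ketone (in equilibrium with its cyclic hemiketal) with the silyloxy centre intact.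

Step 11
Reactants: 17 (2R)-1-[4,5-bis(benzyloxy)-3-bromo-2-(tert-butyldiphenylsilyloxymethyl)phenyl]-3-[2,4-bis(benzyloxy)-6-hydroxyphenyl]-2-(tert-butyldimethylsilyloxy)propan-1-one
Product: 19 (2R,3R)-2-[4,5-bis(benzyloxy)-3-bromo-2-(tert-butyldiphenylsilyloxymethyl)phenyl]-5,7-bis(benzyloxy)-3-(tert-butyldimethylsilyloxy)chroman, via chromenylium ion 18 (not isolated)
Conditions: Et3SiH, BF3·OEt2, CH2Cl2, −78 to −40 °C
Reagents that add atoms: none
Why: The Lewis acid closes the phenol onto the ketone to a 2-aryl-4H-chromenylium ion in which A(1,2) strain with the aryl group should hold the silyloxy group pseudoaxial, and silane hydride then adds to C2 anti to it (reductive etherification of the C-glycoside type), which should set C2 cis to C3, that is (2R,3R).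

Step 12
Reactants: 19 (2R,3R)-2-[4,5-bis(benzyloxy)-3-bromo-2-(tert-butyldiphenylsilyloxymethyl)phenyl]-5,7-bis(benzyloxy)-3-(tert-butyldimethylsilyloxy)chroman
Product: 20 (2R,3R)-2-[4,5-bis(benzyloxy)-3-bromo-2-(tert-butyldiphenylsilyloxymethyl)phenyl]-5,7-bis(benzyloxy)chroman-3-ol
Conditions: HF·pyridine, pyridine, THF, 0 °C to rt
Reagents that add atoms: none
Why: Fluoride cleaves the tert-butyldimethylsilyl ether much faster than the tert-butyldiphenylsilyl ether, so C3–OH is freed while the benzylic oxygen stays masked and cannot later form a lactol or lactone with it.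

Step 13
Reactants: 20 (2R,3R)-2-[4,5-bis(benzyloxy)-3-bromo-2-(tert-butyldiphenylsilyloxymethyl)phenyl]-5,7-bis(benzyloxy)chroman-3-ol; 21 3,4,5-tris(benzyloxy)benzoic acid
Product: 22 (2R,3R)-2-[4,5-bis(benzyloxy)-3-bromo-2-(tert-butyldiphenylsilyloxymethyl)phenyl]-5,7-bis(benzyloxy)chroman-3-yl 3,4,5-tris(benzyloxy)benzoate
Conditions: EDC·HCl, DMAP, CH2Cl2, rt
Reagents that add atoms: none
Why: Steglich esterification acylates the hindered axial C3 hydroxyl with the benzylated gallic acid without affecting either stereocentre.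

Step 14
Reactants: 22 (2R,3R)-2-[4,5-bis(benzyloxy)-3-bromo-2-(tert-butyldiphenylsilyloxymethyl)phenyl]-5,7-bis(benzyloxy)chroman-3-yl 3,4,5-tris(benzyloxy)benzoate
Product: 23 (2R,3R)-2-[4,5-bis(benzyloxy)-3-bromo-2-(hydroxymethyl)phenyl]-5,7-bis(benzyloxy)chroman-3-yl 3,4,5-tris(benzyloxy)benzoate
Conditions: TBAF, AcOH, THF, rt
Reagents that add atoms: none
Why: Buffered fluoride desilylation frees the benzylic alcohol and leaves the gallate ester intact.

Step 15
Reactants: 23 (2R,3R)-2-[4,5-bis(benzyloxy)-3-bromo-2-(hydroxymethyl)phenyl]-5,7-bis(benzyloxy)chroman-3-yl 3,4,5-tris(benzyloxy)benzoate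
Product: 24 (2R,3R)-2-[4,5-bis(benzyloxy)-3-bromo-2-formylphenyl]-5,7-bis(benzyloxy)chroman-3-yl 3,4,5-tris(benzyloxy)benzoate
Conditions: Dess–Martin periodinane, NaHCO3, CH2Cl2, rt
Reagents that add atoms: none
Why: Dess–Martin oxidation converts the only free hydroxyl, a primary benzylic alcohol, into the aldehyde carbon that becomes C9.

Step 16
Reactants: 24 (2R,3R)-2-[4,5-bis(benzyloxy)-3-bromo-2-formylphenyl]-5,7-bis(benzyloxy)chroman-3-yl 3,4,5-tris(benzyloxy)benzoate
Product: 25 (2R,3R)-2-[4,5-bis(benzyloxy)-3-(1-ethoxyvinyl)-2-formylphenyl]-5,7-bis(benzyloxy)chroman-3-yl 3,4,5-tris(benzyloxy)benzoate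
Conditions: tributyl(1-ethoxyvinyl)stannane, Pd(PPh3)4 (5 mol%), toluene, 100 °C
Reagents that add atoms: tributyl(1-ethoxyvinyl)stannane, CCOC(=C)[Sn](CCCC)(CCCC)CCCC
Why: Stille coupling of the aryl bromide, which the ortho formyl group activates towards oxidative addition, installs the two carbons of C5 and C6 as an enol ether at the ketone oxidation level.

Step 17
Reactants: 25 (2R,3R)-2-[4,5-bis(benzyloxy)-3-(1-ethoxyvinyl)-2-formylphenyl]-5,7-bis(benzyloxy)chroman-3-yl 3,4,5-tris(benzyloxy)benzoate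
Product: 27 (2R,3R)-2-[5,6-bis(benzyloxy)-1-hydroxy-4-oxoisochroman-8-yl]-5,7-bis(benzyloxy)chroman-3-yl 3,4,5-tris(benzyloxy)benzoate (C1 epimers), via open hydroxy ketone 26 (not isolated)
Conditions: OsO4 (2 mol%), NMO, acetone/H2O, rt
Reagents that add atoms: N-methylmorpholine N-oxide, C[N+]1([O-])CCOCC1; water, O
Why: Upjohn dihydroxylation of the electron-rich enol ether gives a hemiketal that loses ethanol to the α-hydroxy ketone, whose hydroxyl adds to the neighbouring aldehyde to close the six-membered lactol (ring-chain tautomerism).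

Step 18
Reactants: 27 (2R,3R)-2-[5,6-bis(benzyloxy)-1-hydroxy-4-oxoisochroman-8-yl]-5,7-bis(benzyloxy)chroman-3-yl 3,4,5-tris(benzyloxy)benzoate
Product: 28 (2R,3R)-2-[1-acetoxy-5,6-bis(benzyloxy)-4-oxoisochroman-8-yl]-5,7-bis(benzyloxy)chroman-3-yl 3,4,5-tris(benzyloxy)benzoate (C1 epimers)
Conditions: Ac2O, pyridine, DMAP (cat.), CH2Cl2, 0 °C
Reagents that add atoms: acetic anhydride, CC(=O)OC(C)=O
Why: Acetylation of the lactol hydroxyl under cold, weakly basic conditions gives the acetal acetate that serves as leaving group for ylide formation before any elimination sets in.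

Step 19
Reactants: 8 (3R)-5,7-bis(benzyloxy)-3-hydroxychroman-2-one
Product: 29 (3R)-3,5,7-tris(benzyloxy)chroman-2-one
Conditions: BnBr, Ag2O, 4 Å molecular sieves, CH2Cl2, rt
Reagents that add atoms: benzyl bromide, BrCc1ccccc1
Why: Silver oxide-mediated benzylation etherifies the α-hydroxy lactone under nearly neutral conditions, which avoids enolisation at C3 and opening of the aryl lactone.

Step 20
Reactants: 29 (3R)-3,5,7-tris(benzyloxy)chroman-2-one
Product: 30 (4R)-4-(benzyloxy)-5-[2,4-bis(benzyloxy)-6-hydroxyphenyl]-1-(trimethylsilyl)pent-1-yn-3-one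
Conditions: (trimethylsilyl)acetylene, n-BuLi, THF, −78 °C; BF3·OEt2, −78 °C; then 29, −78 °C; H2O
Reagents that add atoms: (trimethylsilyl)acetylene, C#C[Si](C)(C)C
Why: In the Yamaguchi ynone synthesis the alkynyl–BF3 species adds once to the lactone and the boron-bound tetrahedral intermediate persists until work-up, so the reaction stops at the ynone with its phenol released.

Step 21
Reactants: 30 (4R)-4-(benzyloxy)-5-[2,4-bis(benzyloxy)-6-hydroxyphenyl]-1-(trimethylsilyl)pent-1-yn-3-one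
Product: 31 (3S,4R)-4-(benzyloxy)-5-[2,4-bis(benzyloxy)-6-hydroxyphenyl]-1-(trimethylsilyl)pent-1-yn-3-ol
Conditions: Zn(BH4)2, Et2O, −30 to 0 °C
Reagents that add atoms: none
Why: Zinc chelation between the ketone and the α-benzyloxy oxygen (Cram chelate model) directs hydride to the face opposite the arylmethyl group and should give the anti (3S,4R) alcohol.

Step 22
Reactants: 31 (3S,4R)-4-(benzyloxy)-5-[2,4-bis(benzyloxy)-6-hydroxyphenyl]-1-(trimethylsilyl)pent-1-yn-3-ol
Product: 32 (2R,3R)-3,5,7-tris(benzyloxy)-2-[(trimethylsilyl)ethynyl]chroman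
Conditions: PPh3, DIAD, THF, 0 °C to rt
Reagents that add atoms: none
Why: In an intramolecular Mitsunobu etherification the phenol displaces the activated propargylic hydroxyl by a 6-exo-tet SN2 closure with inversion, which turns the (3S) carbinol into the (2R) centre cis to the C3 benzyloxy group.

Step 23
Reactants: 32 (2R,3R)-3,5,7-tris(benzyloxy)-2-[(trimethylsilyl)ethynyl]chroman
Product: 33 (2R,3R)-3,5,7-tris(benzyloxy)-2-ethynylchroman
Conditions: K2CO3 (cat.), MeOH/THF, rt
Reagents that add atoms: none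
Why: Carbonate-catalysed methanolysis of the alkynylsilane frees the terminal alkyne under conditions too mild to epimerise the propargylic ether centre.

Step 24
Reactants: 33 (2R,3R)-3,5,7-tris(benzyloxy)-2-ethynylchroman
Product: 35 3-[(2R,3R)-3,5,7-tris(benzyloxy)chroman-2-yl]prop-2-ynal, via lithium acetylide 34 (not isolated)
Conditions: n-BuLi, THF, −78 °C; DMF, −78 to 0 °C; reverse quench into aq. KH2PO4
Reagents that add atoms: N,N-dimethylformamide, CN(C)C=O
Why: Deprotonation of the terminal alkyne and formylation of the acetylide with DMF, followed by a buffered reverse quench that keeps the liberated dimethylamine from adding to the ynal, gives the acceptor-activated alkyne.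

Step 25
Reactants: 28 (2R,3R)-2-[1-acetoxy-5,6-bis(benzyloxy)-4-oxoisochroman-8-yl]-5,7-bis(benzyloxy)chroman-3-yl 3,4,5-tris(benzyloxy)benzoate; 35 3-[(2R,3R)-3,5,7-tris(benzyloxy)chroman-2-yl]prop-2-ynal
Product: 37 oxygen-bridged [5+2] cycloadduct bearing flavan B on C7 plus formyl on C8 (bridgeheads C6/C9 unassigned), via benzopyrylium olate 36 (not isolated)
Conditions: iPr2NEt (slow addition), MeCN, 0 °C to rt
Reagents that add atoms: none
Why: Ionisation of the acetal acetate, assisted by the para benzyloxy group, and loss of a C6 proton to the hindered amine should give the 2-benzopyrylium-4-olate 36, a carbonyl ylide. The ylide adds across the triple bond of 35 in a concerted but asynchronous [5+2] (1,3-dipolar) cycloaddition, for which the closest known reactions are additions of oxidopyrylium and 2-benzopyrylium-4-olate ylides to acceptor-substituted alkynes. The seven-membered carbocycle closes by suprafacial bonding of both ylide termini, C6 and C9, to the two alkyne carbons, which leaves the ring oxygen as the one-atom bridge of a bicyclo[3.2.1] adduct. The two new stereocentres are the bridgeheads C6 and C9, which the oxygen bridge ties cis to each other; their sense relative to the flavans is not controlled and need not be, because both are erased on ring opening. The selectivity that matters is regiochemical: the enolate-like C6 must bond to the alkyne carbon carrying flavan B and C9 to the formyl-bearing carbon, which the polarisation of the ynal (acceptor coefficient largest at the β carbon) secures and sterics reinforce, since the small formyl-bearing carbon ends next to the crowded C9. The flavan centres and the ester are spectators, and the hindered base is chosen so that the ynal is neither attacked in a conjugate sense nor deprotonated at its propargylic position.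

Step 26
Reactants: 37 oxygen-bridged [5+2] cycloadduct bearing flavan B on C7 plus formyl on C8
Product: 38 oxygen-bridged adduct with hydrogen on C8 (bridgeheads C6/C9 unassigned)
Conditions: RhCl(PPh3)3 (1.1 equiv), toluene, 100 °C
Reagents that add atoms: none
Why: Tsuji–Wilkinson decarbonylation (oxidative addition of the formyl C–H bond to monovalent rhodium, carbon monoxide extrusion and reductive elimination) replaces the formyl group on C8 by hydrogen and leaves the C7–C8 double bond in place.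

Step 27
Reactants: 38 oxygen-bridged adduct with hydrogen on C8
Product: 39 deca-O-benzyl benzotropolone (free C6 hydroxyl; all ten other hydroxyls of the target benzylated)
Conditions: CF3CO2H, CH2Cl2, 0 °C to rt
Reagents that add atoms: none
Why: Protonation of the bridging oxygen cleaves the benzylic and allylic C9–O bond, and loss of the C6 proton from the stabilised cation gives the C5 ketone, the C6 hydroxyl and the C8–C9 double bond of the aromatic benzotropolone (acid-mediated opening of an oxa-bridged [5+2] adduct), which removes both bridgehead stereocentres.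

Step 28
Reactants: 39 deca-O-benzyl benzotropolone
Product: 40 target compound CNP0217128.1
Conditions: H2 (1 atm), Pd(OH)2/C, THF/MeOH, rt
Reagents that add atoms: none
Why: Hydrogenolysis cleaves all ten benzyl ethers under neutral conditions that should leave the gallate ester, the tropolone ring and the four flavan stereocentres unchanged.

Compound list
1 | 3,5-bis(benzyloxy)phenol | Oc1cc(OCc9ccccc9)cc(OCc9ccccc9)c1 | starting material
2 | 1,3-bis(benzyloxy)-5-(methoxymethoxy)benzene | COCOc1cc(OCc9ccccc9)cc(OCc9ccccc9)c1 | intermediate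
3 | methyl (R)-glycidate | COC(=O)[C@H]1CO1 | starting material
4 | [2,4-bis(benzyloxy)-6-(methoxymethoxy)phenyl]lithium | [Li]c1c(OCOC)cc(OCc9ccccc9)cc1OCc9ccccc9 | intermediate
5 | [2,4-bis(benzyloxy)-6-(methoxymethoxy)phenyl]magnesium bromide | Br[Mg]c1c(OCOC)cc(OCc9ccccc9)cc1OCc9ccccc9 | intermediate
6 | methyl (2R)-3-[2,4-bis(benzyloxy)-6-(methoxymethoxy)phenyl]-2-hydroxypropanoate | COC(=O)[C@H](O)Cc1c(OCOC)cc(OCc9ccccc9)cc1OCc9ccccc9 | intermediate
7 | methyl (2R)-3-[2,4-bis(benzyloxy)-6-hydroxyphenyl]-2-hydroxypropanoate | COC(=O)[C@H](O)Cc1c(O)cc(OCc9ccccc9)cc1OCc9ccccc9 | intermediate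
8 | (3R)-5,7-bis(benzyloxy)-3-hydroxychroman-2-one | O=C1Oc2cc(OCc9ccccc9)cc(OCc9ccccc9)c2C[C@H]1O | intermediate
9 | (3R)-5,7-bis(benzyloxy)-3-(tert-butyldimethylsilyloxy)chroman-2-one | O=C1Oc2cc(OCc9ccccc9)cc(OCc9ccccc9)c2C[C@H]1O[Si](C)(C)C(C)(C)C | intermediate
10 | 2-bromoisovanillin | COc1ccc(C=O)c(Br)c1O | starting material
11 | 2-bromo-3-hydroxy-6-iodo-4-methoxybenzaldehyde | COc1cc(I)c(C=O)c(Br)c1O | intermediate
12 | 2-bromo-3,4-dihydroxy-6-iodobenzaldehyde | Oc1cc(I)c(C=O)c(Br)c1O | intermediate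
13 | 3,4-bis(benzyloxy)-2-bromo-6-iodobenzaldehyde | O=Cc1c(I)cc(OCc9ccccc9)c(OCc9ccccc9)c1Br | intermediate
14 | [3,4-bis(benzyloxy)-2-bromo-6-iodophenyl]methanol | OCc1c(I)cc(OCc9ccccc9)c(OCc9ccccc9)c1Br | intermediate
15 | tert-butyl{[3,4-bis(benzyloxy)-2-bromo-6-iodophenyl]methoxy}diphenylsilane | CC(C)(C)[Si](OCc1c(I)cc(OCc9ccccc9)c(OCc9ccccc9)c1Br)(c1ccccc1)c1ccccc1 | intermediate
16 | aryllithium from 15 (lithium in place of iodine) | CC(C)(C)[Si](OCc1c([Li])cc(OCc9ccccc9)c(OCc9ccccc9)c1Br)(c1ccccc1)c1ccccc1 | intermediate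
17 | (2R)-1-[4,5-bis(benzyloxy)-3-bromo-2-(tert-butyldiphenylsilyloxymethyl)phenyl]-3-[2,4-bis(benzyloxy)-6-hydroxyphenyl]-2-(tert-butyldimethylsilyloxy)propan-1-one | O=C([C@@H](Cc1c(O)cc(OCc9ccccc9)cc1OCc9ccccc9)O[Si](C)(C)C(C)(C)C)c1cc(OCc9ccccc9)c(OCc9ccccc9)c(Br)c1CO[Si](c1ccccc1)(c1ccccc1)C(C)(C)C | intermediate
18 | (3R)-2-aryl-5,7-bis(benzyloxy)-3-(tert-butyldimethylsilyloxy)-4H-chromenylium ion (aryl as in 17) | CC(C)(C)[Si](C)(C)O[C@@H]1Cc2c(OCc9ccccc9)cc(OCc9ccccc9)cc2[O+]=C1c1cc(OCc9ccccc9)c(OCc9ccccc9)c(Br)c1CO[Si](c1ccccc1)(c1ccccc1)C(C)(C)C | intermediate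
19 | (2R,3R)-2-[4,5-bis(benzyloxy)-3-bromo-2-(tert-butyldiphenylsilyloxymethyl)phenyl]-5,7-bis(benzyloxy)-3-(tert-butyldimethylsilyloxy)chroman | CC(C)(C)[Si](C)(C)O[C@@H]1Cc2c(OCc9ccccc9)cc(OCc9ccccc9)cc2O[C@@H]1c1cc(OCc9ccccc9)c(OCc9ccccc9)c(Br)c1CO[Si](c1ccccc1)(c1ccccc1)C(C)(C)C | intermediate
20 | (2R,3R)-2-[4,5-bis(benzyloxy)-3-bromo-2-(tert-butyldiphenylsilyloxymethyl)phenyl]-5,7-bis(benzyloxy)chroman-3-ol | O[C@@H]1Cc2c(OCc9ccccc9)cc(OCc9ccccc9)cc2O[C@@H]1c1cc(OCc9ccccc9)c(OCc9ccccc9)c(Br)c1CO[Si](c1ccccc1)(c1ccccc1)C(C)(C)C | intermediate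
21 | 3,4,5-tris(benzyloxy)benzoic acid | OC(=O)c1cc(OCc9ccccc9)c(OCc9ccccc9)c(OCc9ccccc9)c1 | starting material
22 | 3-O-[3,4,5-tris(benzyloxy)benzoyl] ester of 20 | O=C(O[C@@H]1Cc2c(OCc9ccccc9)cc(OCc9ccccc9)cc2O[C@@H]1c1cc(OCc9ccccc9)c(OCc9ccccc9)c(Br)c1CO[Si](c1ccccc1)(c1ccccc1)C(C)(C)C)c1cc(OCc9ccccc9)c(OCc9ccccc9)c(OCc9ccccc9)c1 | intermediate
23 | (2R,3R)-2-[4,5-bis(benzyloxy)-3-bromo-2-(hydroxymethyl)phenyl]-5,7-bis(benzyloxy)chroman-3-yl 3,4,5-tris(benzyloxy)benzoate | O=C(O[C@@H]1Cc2c(OCc9ccccc9)cc(OCc9ccccc9)cc2O[C@@H]1c1cc(OCc9ccccc9)c(OCc9ccccc9)c(Br)c1CO)c1cc(OCc9ccccc9)c(OCc9ccccc9)c(OCc9ccccc9)c1 | intermediate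
24 | (2R,3R)-2-[4,5-bis(benzyloxy)-3-bromo-2-formylphenyl]-5,7-bis(benzyloxy)chroman-3-yl 3,4,5-tris(benzyloxy)benzoate | O=C(O[C@@H]1Cc2c(OCc9ccccc9)cc(OCc9ccccc9)cc2O[C@@H]1c1cc(OCc9ccccc9)c(OCc9ccccc9)c(Br)c1C=O)c1cc(OCc9ccccc9)c(OCc9ccccc9)c(OCc9ccccc9)c1 | intermediate
25 | (2R,3R)-2-[4,5-bis(benzyloxy)-3-(1-ethoxyvinyl)-2-formylphenyl]-5,7-bis(benzyloxy)chroman-3-yl 3,4,5-tris(benzyloxy)benzoate | O=C(O[C@@H]1Cc2c(OCc9ccccc9)cc(OCc9ccccc9)cc2O[C@@H]1c1cc(OCc9ccccc9)c(OCc9ccccc9)c(C(=C)OCC)c1C=O)c1cc(OCc9ccccc9)c(OCc9ccccc9)c(OCc9ccccc9)c1 | intermediate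
26 | (2R,3R)-2-[4,5-bis(benzyloxy)-2-formyl-3-(hydroxyacetyl)phenyl]-5,7-bis(benzyloxy)chroman-3-yl 3,4,5-tris(benzyloxy)benzoate | O=C(O[C@@H]1Cc2c(OCc9ccccc9)cc(OCc9ccccc9)cc2O[C@@H]1c1cc(OCc9ccccc9)c(OCc9ccccc9)c(C(=O)CO)c1C=O)c1cc(OCc9ccccc9)c(OCc9ccccc9)c(OCc9ccccc9)c1 | intermediate
27 | (2R,3R)-2-[5,6-bis(benzyloxy)-1-hydroxy-4-oxoisochroman-8-yl]-5,7-bis(benzyloxy)chroman-3-yl 3,4,5-tris(benzyloxy)benzoate (C1 epimers) | O=C(O[C@@H]1Cc2c(OCc9ccccc9)cc(OCc9ccccc9)cc2O[C@@H]1c1cc(OCc9ccccc9)c(OCc9ccccc9)c2C(=O)COC(O)c12)c1cc(OCc9ccccc9)c(OCc9ccccc9)c(OCc9ccccc9)c1 | intermediate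
28 | (2R,3R)-2-[1-acetoxy-5,6-bis(benzyloxy)-4-oxoisochroman-8-yl]-5,7-bis(benzyloxy)chroman-3-yl 3,4,5-tris(benzyloxy)benzoate (C1 epimers; A half) | O=C(O[C@@H]1Cc2c(OCc9ccccc9)cc(OCc9ccccc9)cc2O[C@@H]1c1cc(OCc9ccccc9)c(OCc9ccccc9)c2C(=O)COC(OC(C)=O)c12)c1cc(OCc9ccccc9)c(OCc9ccccc9)c(OCc9ccccc9)c1 | intermediate
29 | (3R)-3,5,7-tris(benzyloxy)chroman-2-one | O=C1Oc2cc(OCc9ccccc9)cc(OCc9ccccc9)c2C[C@H]1OCc9ccccc9 | intermediate
30 | (4R)-4-(benzyloxy)-5-[2,4-bis(benzyloxy)-6-hydroxyphenyl]-1-(trimethylsilyl)pent-1-yn-3-one | C[Si](C)(C)C#CC(=O)[C@@H](Cc1c(O)cc(OCc9ccccc9)cc1OCc9ccccc9)OCc9ccccc9 | intermediate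
31 | (3S,4R)-4-(benzyloxy)-5-[2,4-bis(benzyloxy)-6-hydroxyphenyl]-1-(trimethylsilyl)pent-1-yn-3-ol | C[Si](C)(C)C#C[C@H](O)[C@@H](Cc1c(O)cc(OCc9ccccc9)cc1OCc9ccccc9)OCc9ccccc9 | intermediate
32 | (2R,3R)-3,5,7-tris(benzyloxy)-2-[(trimethylsilyl)ethynyl]chroman | C[Si](C)(C)C#C[C@H]1Oc2cc(OCc9ccccc9)cc(OCc9ccccc9)c2C[C@H]1OCc9ccccc9 | intermediate
33 | (2R,3R)-3,5,7-tris(benzyloxy)-2-ethynylchroman | C#C[C@H]1Oc2cc(OCc9ccccc9)cc(OCc9ccccc9)c2C[C@H]1OCc9ccccc9 | intermediate
34 | lithium acetylide of 33 | [Li]C#C[C@H]1Oc2cc(OCc9ccccc9)cc(OCc9ccccc9)c2C[C@H]1OCc9ccccc9 | intermediate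
35 | 3-[(2R,3R)-3,5,7-tris(benzyloxy)chroman-2-yl]prop-2-ynal (B half) | O=CC#C[C@H]1Oc2cc(OCc9ccccc9)cc(OCc9ccccc9)c2C[C@H]1OCc9ccccc9 | intermediate
36 | 2-benzopyrylium-4-olate from 28 (5,6-bis(benzyloxy); galloylated flavan A on C8) | O=C(O[C@@H]1Cc2c(OCc9ccccc9)cc(OCc9ccccc9)cc2O[C@@H]1c1cc(OCc9ccccc9)c(OCc9ccccc9)c2c([O-])c[o+]cc12)c1cc(OCc9ccccc9)c(OCc9ccccc9)c(OCc9ccccc9)c1 | intermediate
37 | oxygen-bridged cycloadduct: 6,9-epoxy-6,9-dihydrobenzo[7]annulen-5-one with galloylated flavan A on C1, benzyloxy on C3 and C4, flavan B on C7, formyl on C8 (bridgeheads unassigned) | O=C(O[C@@H]1Cc2c(OCc9ccccc9)cc(OCc9ccccc9)cc2O[C@@H]1c1cc(OCc9ccccc9)c(OCc9ccccc9)c2C(=O)C3OC(C(C=O)=C3[C@H]5Oc6cc(OCc9ccccc9)cc(OCc9ccccc9)c6C[C@H]5OCc9ccccc9)c12)c1cc(OCc9ccccc9)c(OCc9ccccc9)c(OCc9ccccc9)c1 | intermediate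
38 | oxygen-bridged adduct as 37 with hydrogen in place of the C8 formyl group (bridgeheads unassigned) | O=C(O[C@@H]1Cc2c(OCc9ccccc9)cc(OCc9ccccc9)cc2O[C@@H]1c1cc(OCc9ccccc9)c(OCc9ccccc9)c2C(=O)C3OC(C=C3[C@H]5Oc6cc(OCc9ccccc9)cc(OCc9ccccc9)c6C[C@H]5OCc9ccccc9)c12)c1cc(OCc9ccccc9)c(OCc9ccccc9)c(OCc9ccccc9)c1 | intermediate
39 | deca-O-benzyl benzotropolone (target with every hydroxyl except the C6 tropolone hydroxyl benzylated) | O=C(O[C@@H]1Cc2c(OCc9ccccc9)cc(OCc9ccccc9)cc2O[C@@H]1c1cc(OCc9ccccc9)c(OCc9ccccc9)c2c(=O)c(O)c([C@H]3Oc4cc(OCc9ccccc9)cc(OCc9ccccc9)c4C[C@H]3OCc9ccccc9)ccc12)c1cc(OCc9ccccc9)c(OCc9ccccc9)c(OCc9ccccc9)c1 | intermediate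
40 | CNP0217128.1 | O=C(O[C@@H]1Cc2c(O)cc(O)cc2O[C@@H]1c1cc(O)c(O)c2c(=O)c(O)c([C@H]3Oc4cc(O)cc(O)c4C[C@H]3O)ccc12)c1cc(O)c(O)c(O)c1 | target

Total step count: 28.
Longest linear sequence: 18 steps (from 10 through steps 5 to 18, then steps 25 to 28).

Steps most likely to fail

Step 25. The amine may add to, or isomerise, the ynal before the ylide is trapped, and the ylide may dimerise because the hindered disubstituted alkyne reacts slowly. The fallback generates the same carbonyl ylide without base by the rhodium carbenoid route. It sets out from 25: NBS in THF/H2O at 0 °C should convert the enol ether into the bromomethyl ketone F1; N,N′-ditosylhydrazine and DBU in THF should then give the diazo ketone F2. With Rh2(OAc)4 (catalytic) in CH2Cl2 and 35 present, the carbenoid is captured by the ortho formyl oxygen to form 36 under neutral conditions, and its cycloaddition with 35 returns to the route at 37.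

Step 11. Hydride may be delivered to the wrong face of the chromenylium ion, losing the cis relationship, or the neighbouring silyl ether oxygen may participate and lead to ring-opened reduction. The fallback separates the two events and sets out from 17. The ketone is reduced under catalyst control (BH3·SMe2, 2-methyl-CBS-oxazaborolidine of the sense that gives the (1S) carbinol) to the (1S,2R)-hydroxy silyl ether F3. Intramolecular Mitsunobu etherification (PPh3, DIAD, THF) then closes the ring with inversion at the benzylic carbon and returns to 19.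

Step 26. Oxidative addition at the formyl group on the tetrasubstituted, bridged alkene may be slow, and the temperature then required may decompose the strained adduct. The fallback removes the formyl group at the aromatic stage instead and sets out from 37. CF3CO2H in CH2Cl2 should first open the bridge to the 8-formyl benzotropolone F4, whose aldehyde is planar, unhindered and thermally robust. Its decarbonylation with RhCl(PPh3)3 in refluxing toluene returns to the route at 39.

Further compounds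
F1 | step 25 | (2R,3R)-2-[4,5-bis(benzyloxy)-3-(bromoacetyl)-2-formylphenyl]-5,7-bis(benzyloxy)chroman-3-yl 3,4,5-tris(benzyloxy)benzoate | O=C(O[C@@H]1Cc2c(OCc9ccccc9)cc(OCc9ccccc9)cc2O[C@@H]1c1cc(OCc9ccccc9)c(OCc9ccccc9)c(C(=O)CBr)c1C=O)c1cc(OCc9ccccc9)c(OCc9ccccc9)c(OCc9ccccc9)c1
F2 | step 25 | (2R,3R)-2-[4,5-bis(benzyloxy)-3-(diazoacetyl)-2-formylphenyl]-5,7-bis(benzyloxy)chroman-3-yl 3,4,5-tris(benzyloxy)benzoate | O=C(O[C@@H]1Cc2c(OCc9ccccc9)cc(OCc9ccccc9)cc2O[C@@H]1c1cc(OCc9ccccc9)c(OCc9ccccc9)c(C(=O)C=[N+]=[N-])c1C=O)c1cc(OCc9ccccc9)c(OCc9ccccc9)c(OCc9ccccc9)c1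
F3 | step 11 | (1S,2R)-1-[4,5-bis(benzyloxy)-3-bromo-2-(tert-butyldiphenylsilyloxymethyl)phenyl]-3-[2,4-bis(benzyloxy)-6-hydroxyphenyl]-2-(tert-butyldimethylsilyloxy)propan-1-ol | O[C@H]([C@@H](Cc1c(O)cc(OCc9ccccc9)cc1OCc9ccccc9)O[Si](C)(C)C(C)(C)C)c1cc(OCc9ccccc9)c(OCc9ccccc9)c(Br)c1CO[Si](c1ccccc1)(c1ccccc1)C(C)(C)C
F4 | step 26 | deca-O-benzyl 8-formyl benzotropolone (39 with a formyl group on C8) | O=C(O[C@@H]1Cc2c(OCc9ccccc9)cc(OCc9ccccc9)cc2O[C@@H]1c1cc(OCc9ccccc9)c(OCc9ccccc9)c2c(=O)c(O)c([C@H]3Oc4cc(OCc9ccccc9)cc(OCc9ccccc9)c4C[C@H]3OCc9ccccc9)c(C=O)cc12)c1cc(OCc9ccccc9)c(OCc9ccccc9)c(OCc9ccccc9)c1
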